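**Retrosynthetic overview** (C1 = CO2H, C3/C4/C5 = ring carbons, C1'–C16' = side chain)
1. The acid-labile triene is installed last. The C9'=C10' bond is cut (HWE) to give a dioxolane aldehyde-acid and a (2E,4E)-heptadienyl phosphonate.
2. The C2–C3 bond is cut to give a C3 peroxycarbenium ion (from the peroxyhemiketal) and the bis-silyl ketene acetal of acetic acid.
3. The 1,2-dioxolane comes from a β-hydroperoxy ketone. Its C5–OO bond is made by H2O2 opening of an (R)-2,2,4-trisubstituted oxetane with inversion.
4. Key C3–C4 bond: the oxetane comes from an (R)-2,2-disubstituted epoxide and an α-sulfonimidoyl ethyl carbanion. This carbanion is an acetaldehyde/acetyl C1-anion that carries its own leaving group, so it joins two naturally electrophilic carbons.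
5. The epoxide comes from dodec-11-en-2-one, which comes from undec-10-enoic acid. Ring order: oxirane (step 2), then oxetane (step 4), then 1,2-dioxolane (step 6).

**Assumption:** commercial hepta-2,4-dienal is the (2E,4E) isomer, and the (R)-BINOL-derived La/Li catalyst is taken to give (R)-5; if the first run shows the opposite sense, the (S)-BINOL catalyst is used and nothing else changes.

**Step 1**
Reactants: 1 undec-10-enoic acid
Product: 3 dodec-11-en-2-one, via dilithium gem-diolate 2 (not isolated)
Conditions: MeLi (2.1 equiv), Et2O, 0 °C → rt; inverse quench into ice-cold 1 M HCl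
Reagents that add atoms: methyllithium, [Li]C
Why: In this carboxylate-to-ketone organolithium addition the first MeLi deprotonates the acid and the second gives a gem-diolate that cannot collapse until the quench, so over-addition is blocked; no stereocenter is formed.

**Step 2**
Reactants: 3 dodec-11-en-2-one
Product: 5 (2R)-2-(dec-9-en-1-yl)-2-methyloxirane, via sulfoxonium betaine 4 (not isolated)
Conditions: Me2S(O)=CH2 (1.2 equiv, pre-formed from Me3S(O)Cl + NaH, THF, reflux, filtered), LaLi3[(R)-BINOLate]3 (5 mol %, from La(OiPr)3, (R)-BINOL, n-BuLi), [2,4,6-(MeO)3C6H2]3P=O (5 mol %), 5 Å MS, THF, rt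
Reagents that add atoms: dimethylsulfoxonium methylide, C[S+](C)(=O)[CH2-]
Why: In this catalytic asymmetric Corey–Chaykovsky epoxidation the La/Li binaphthoxide binds ketone and ylide together, distinguishes methyl from the long alkyl group (methyl alkyl ketones typically give above 90 % ee) and delivers CH2 to one face, which sets the future C5 as R.

**Step 3**
Reactants: 6 ethyl phenyl sulfoxide (racemic)
Product: 7 S-ethyl-S-phenyl-N-tosylsulfoximine (racemic)
Conditions: PhI=NTs (1.1 equiv), Cu(OTf)2 (5 mol %), MeCN, rt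
Reagents that add atoms: [N-(p-tolylsulfonyl)imino]phenyliodinane, Cc1ccc(cc1)S(=O)(=O)N=Ic1ccccc1
Why: This copper-nitrenoid imidation of a sulfoxide transfers NTs to the sulfur lone pair cleanly, and the sulfur configuration is irrelevant because sulfur is expelled in step 4.

**Step 4 (key step)**
Reactants: 5 (2R)-2-(dec-9-en-1-yl)-2-methyloxirane; 7 S-ethyl-S-phenyl-N-tosylsulfoximine
Product: 10 (2R,4RS)-2-(dec-9-en-1-yl)-2,4-dimethyloxetane, via sodio sulfoximine 8 (not isolated), via alkoxide adduct 9 (not isolated)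
Conditions: 7 (2.5 equiv), NaH (2.4 equiv), DMSO, rt, 30 min; then 5, 50 °C, 24 h; H2O quench
Reagents that add atoms: none
Why: Proposed new method: carbanion 8 is an acetaldehyde C1-anion (a masked acetyl anion, since this carbon becomes the C3 carbonyl in step 6) that carries its own nucleofuge, so it opens the epoxide by SN2 attack at the unhindered CH2 (C4, itself an electrophilic carbon) without touching the C5–O bond or its R configuration, and the tertiary alkoxide 9 then expels the N-tosylbenzenesulfinamide anion in a 4-exo-tet closure; the closest known reaction type is the epoxide-to-oxetane ring expansion with dimethylsulfoxonium methylide or with the S-methyl analogue of 7, of which this is the ethylidene-transfer homologue, and the new oxetane C4 centre forms as a mixture that is erased in step 6.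

**Step 5**
Reactants: 10 (2R,4RS)-2-(dec-9-en-1-yl)-2,4-dimethyloxetane
Product: 11 (2RS,4S)-4-hydroperoxy-4-methyltetradec-13-en-2-ol
Conditions: anhydrous H2O2 (ca. 3 M in Et2O, 10 equiv), TMSOTf (0.2 equiv), Et2O, −78 → 0 °C
Reagents that add atoms: hydrogen peroxide, OO
Why: In this Lewis-acid-promoted perhydrolysis the activated oxetane is attacked by H2O2 at the cation-stabilising tertiary carbon from the backside (borderline SN2), so the R ether carbon becomes the S hydroperoxide carbon (target C5) with inversion, and the terminal alkene is too poor a nucleophile to interfere.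

**Step 6**
Reactants: 11 (2RS,4S)-4-hydroperoxy-4-methyltetradec-13-en-2-ol
Product: 13 (3RS,5S)-5-(dec-9-en-1-yl)-3,5-dimethyl-1,2-dioxolan-3-ol, via hydroperoxy ketone 12 (not isolated)
Conditions: Dess–Martin periodinane (1.2 equiv), CH2Cl2, 0 °C → rt
Reagents that add atoms: none
Why: Dess–Martin oxidation touches only the secondary carbinol because the tertiary OOH has no α-hydrogen, and the β-hydroperoxy ketone closes spontaneously to the five-membered peroxyhemiketal, leaving C5 untouched and C3 as an inconsequential anomeric mixture.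

**Step 7**
Reactants: 14 trimethylsilyl acetate
Product: 16 1,1-bis(trimethylsilyloxy)ethene, via lithium enolate 15 (not isolated)
Conditions: LDA (1.05 equiv), THF, −78 °C; TMSCl (1.1 equiv), −78 °C → rt; distillation
Reagents that add atoms: chlorotrimethylsilane, C[Si](C)(C)Cl
Why: Kinetic enolisation followed by O-silylation of the ester enolate gives the acetic acid bis-silyl ketene acetal, which releases a free acid directly after C–C bond formation.

**Step 8**
Reactants: 13 (3RS,5S)-5-(dec-9-en-1-yl)-3,5-dimethyl-1,2-dioxolan-3-ol; 16 1,1-bis(trimethylsilyloxy)ethene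
Product: 20 2-[(3R,5S)-5-(dec-9-en-1-yl)-3,5-dimethyl-1,2-dioxolan-3-yl]acetic acid, via silyl peroxyketal 17 (not isolated), via peroxycarbenium triflate 18 (not isolated), via silyl ester 19 (not isolated)
Conditions: 16 (3 equiv), TMSOTf (0.3 equiv), CH2Cl2, −78 → −40 °C; pH 4 buffer; chromatography (removes the C3 epimer)
Reagents that add atoms: none
Why: In this Mukaiyama-type SN1 alkylation of a peroxycarbenium ion (known for 3-alkoxy-1,2-dioxolanes with silyl ketene acetals) 16 first silylates the hemiketal OH, TMSOTf ionises 17 to the planar cation 18 without touching C5 or the O–O bond, and the ketene acetal attacks inside the C5-flap envelope syn to the smaller pseudoaxial methyl and anti to the decenyl chain, which sets C3 as R (trans), though only about 2:1 is expected because C5 carries two similar alkyl groups, and silyl ester 19 gives the free acid on work-up.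

**Step 9**
Reactants: 20 2-[(3R,5S)-5-(dec-9-en-1-yl)-3,5-dimethyl-1,2-dioxolan-3-yl]acetic acid
Product: 22 2-[(3R,5S)-3,5-dimethyl-5-(9-oxononyl)-1,2-dioxolan-3-yl]acetic acid, via primary ozonide 21 (not isolated)
Conditions: O3, pyridine (3 equiv), CH2Cl2, −78 °C
Reagents that add atoms: ozone, [O-][O+]=O
Why: In this pyridine-promoted ozonolysis the carbonyl oxide is decomposed directly to the aldehyde, so no reductant that could attack the dioxolane O–O bond is needed, and both stereocenters are remote and unaffected.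

**Step 10**
Reactants: 23 (2E,4E)-hepta-2,4-dienal
Product: 24 (2E,4E)-hepta-2,4-dien-1-ol
Conditions: NaBH4 (0.3 equiv), MeOH, 0 °C
Reagents that add atoms: none
Why: Borohydride 1,2-reduction of the dienal is clean at 0 °C and both E alkenes are retained.

**Step 11**
Reactants: 24 (2E,4E)-hepta-2,4-dien-1-ol
Product: 26 diethyl [(2E,4E)-hepta-2,4-dien-1-yl]phosphonate, via dienyl bromide 25 (not isolated)
Conditions: PBr3 (0.4 equiv), Et2O, −10 °C; crude bromide, P(OEt)3 (1.5 equiv), 115 °C
Reagents that add atoms: phosphorus tribromide, BrP(Br)Br; triethyl phosphite, CCOP(OCC)OCC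
Why: Bromination followed by a Michaelis–Arbuzov reaction works because the labile primary dienyl bromide is used crude and reacts with phosphite at the primary terminus, keeping the conjugated E,E diene.

**Step 12**
Reactants: 22 2-[(3R,5S)-3,5-dimethyl-5-(9-oxononyl)-1,2-dioxolan-3-yl]acetic acid; 26 diethyl [(2E,4E)-hepta-2,4-dien-1-yl]phosphonate
Product: 29 2-[(3R,5S)-5-[(9E,11E,13E)-hexadeca-9,11,13-trien-1-yl]-3,5-dimethyl-1,2-dioxolan-3-yl]acetic acid (target), via lithio phosphonate 27 (not isolated), via lithium carboxylate 28 (not isolated)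
Conditions: 26 (2.0 equiv), LiHMDS (2.0 equiv), THF, −78 °C; 22 + LiHMDS (1.0 equiv), THF, −78 °C; combine, −78 → 0 °C; dilute HCl to pH 4
Reagents that add atoms: none
Why: In this Horner–Wadsworth–Emmons olefination reversible addition of the allylic phosphonate anion and elimination through the less crowded adduct make the new C9'=C10' bond E (typically at least 10:1), the other two E alkenes come from 23, the carboxylate prevents C2 deprotonation (no E1cB ring opening), and the fully substituted dioxolane has no α-hydrogen for base-induced cleavage.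

**Compound list**
1 | undec-10-enoic acid | C=CCCCCCCCCC(=O)O | starting material
2 | dilithium dodec-11-ene-2,2-diolate | C=CCCCCCCCCC(C)([O-])[O-].[Li+].[Li+] | intermediate
3 | dodec-11-en-2-one | C=CCCCCCCCCC(C)=O | intermediate
4 | (2R)-1-(dimethyloxosulfonio)-2-methyldodec-11-en-2-olate | C=CCCCCCCCC[C@]([O-])(C)C[S+](C)(C)=O | intermediate
5 | (2R)-2-(dec-9-en-1-yl)-2-methyloxirane | C=CCCCCCCCC[C@]1(C)CO1 | intermediate
6 | ethyl phenyl sulfoxide (racemic) | CCS(=O)c1ccccc1 | starting material
7 | S-ethyl-S-phenyl-N-tosylsulfoximine (racemic) | CCS(=O)(=NS(=O)(=O)c1ccc(C)cc1)c1ccccc1 | intermediate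
8 | sodium α-carbanion of 7 | C[CH-]S(=O)(=NS(=O)(=O)c1ccc(C)cc1)c1ccccc1.[Na+] | intermediate
9 | sodium (2RS,4R)-4-methyl-2-(S-phenyl-N-tosylsulfonimidoyl)tetradec-13-en-4-olate | C=CCCCCCCCC[C@]([O-])(C)CC(C)S(=O)(=NS(=O)(=O)c1ccc(C)cc1)c1ccccc1.[Na+] | intermediate
10 | (2R,4RS)-2-(dec-9-en-1-yl)-2,4-dimethyloxetane | C=CCCCCCCCC[C@]1(C)CC(C)O1 | intermediate
11 | (2RS,4S)-4-hydroperoxy-4-methyltetradec-13-en-2-ol | C=CCCCCCCCC[C@@](OO)(C)CC(C)O | intermediate
12 | (4S)-4-hydroperoxy-4-methyltetradec-13-en-2-one | C=CCCCCCCCC[C@@](OO)(C)CC(C)=O | intermediate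
13 | (3RS,5S)-5-(dec-9-en-1-yl)-3,5-dimethyl-1,2-dioxolan-3-ol | C=CCCCCCCCC[C@@]1(C)CC(C)(O)OO1 | intermediate
14 | trimethylsilyl acetate | CC(=O)O[Si](C)(C)C | starting material
15 | lithium enolate of trimethylsilyl acetate | C=C([O-])O[Si](C)(C)C.[Li+] | intermediate
16 | 1,1-bis(trimethylsilyloxy)ethene | C=C(O[Si](C)(C)C)O[Si](C)(C)C | intermediate
17 | (3RS,5S)-5-(dec-9-en-1-yl)-3,5-dimethyl-3-(trimethylsilyloxy)-1,2-dioxolane | C=CCCCCCCCC[C@@]1(C)CC(C)(O[Si](C)(C)C)OO1 | intermediate
18 | (5S)-5-(dec-9-en-1-yl)-3,5-dimethyl-1,2-dioxolan-3-ylium triflate | C=CCCCCCCCC[C@@]1(C)CC(C)=[O+]O1.[O-]S(=O)(=O)C(F)(F)F | intermediate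
19 | trimethylsilyl 2-[(3R,5S)-5-(dec-9-en-1-yl)-3,5-dimethyl-1,2-dioxolan-3-yl]acetate | C=CCCCCCCCC[C@@]1(C)C[C@](C)(CC(=O)O[Si](C)(C)C)OO1 | intermediate
20 | 2-[(3R,5S)-5-(dec-9-en-1-yl)-3,5-dimethyl-1,2-dioxolan-3-yl]acetic acid | C=CCCCCCCCC[C@@]1(C)C[C@](C)(CC(=O)O)OO1 | intermediate
21 | primary ozonide (1,2,3-trioxolane) of 20 | O1OOCC1CCCCCCCC[C@@]2(C)C[C@](C)(CC(=O)O)OO2 | intermediate
22 | 2-[(3R,5S)-3,5-dimethyl-5-(9-oxononyl)-1,2-dioxolan-3-yl]acetic acid | O=CCCCCCCCC[C@@]1(C)C[C@](C)(CC(=O)O)OO1 | intermediate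
23 | (2E,4E)-hepta-2,4-dienal | CC/C=C/C=C/C=O | starting material
24 | (2E,4E)-hepta-2,4-dien-1-ol | CC/C=C/C=C/CO | intermediate
25 | (2E,4E)-1-bromohepta-2,4-diene | CC/C=C/C=C/CBr | intermediate
26 | diethyl [(2E,4E)-hepta-2,4-dien-1-yl]phosphonate | CC/C=C/C=C/CP(=O)(OCC)OCC | intermediate
27 | lithium α-carbanion of 26 | CC/C=C/C=C/[CH-]P(=O)(OCC)OCC.[Li+] | intermediate
28 | lithium 2-[(3R,5S)-3,5-dimethyl-5-(9-oxononyl)-1,2-dioxolan-3-yl]acetate | O=CCCCCCCCC[C@@]1(C)C[C@](C)(CC(=O)[O-])OO1.[Li+] | intermediate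
29 | 2-[(3R,5S)-5-[(9E,11E,13E)-hexadeca-9,11,13-trien-1-yl]-3,5-dimethyl-1,2-dioxolan-3-yl]acetic acid | CC/C=C/C=C/C=C/CCCCCCCC[C@@]1(C)C[C@](C)(CC(=O)O)OO1 | target

**Total step count:** 12.
**Longest linear sequence:** 8 (steps 1, 2, 4, 5, 6, 8, 9, 12).

**Three steps most likely to fail**

Step 4 (ethylidene-transfer ring expansion). The secondary carbanion is slower than the known methylene reagents, and alkoxide 9 may undergo Grob fragmentation or E2 elimination instead of the 4-exo closure. The fallback sets out from 5. The epoxide is opened with 2-lithio-2-methyl-1,3-dithiane to give the hydroxy dithiane F1. MeI/CaCO3 in aqueous MeCN unmasks the β-hydroxy ketone F2, and NaBH4 gives the 1,3-diol F3. MsCl/Et3N selectively sulfonylates the secondary hydroxyl to the secondary mesylate F4. KOt-Bu then closes the ring through the tertiary alkoxide, and the route is rejoined at 10.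

Step 6 (oxidation beside a free hydroperoxide). The OOH group can ligate to the periodinane and decompose by radical paths. The fallback sets out from 11. 2-Methoxypropene/PPTS masks the OOH group as the 2-methoxyprop-2-yl peroxyketal F5. Dess–Martin oxidation then gives the peroxyketal ketone F6. TsOH in MeOH removes the mask and ketalises in one operation to the 3-methoxy dioxolane F7. F7 is ionised in place of 17 under the step 8 conditions, and the route is rejoined at 20.

Step 8 (weak facial bias, Lewis-acid-sensitive peroxide). The fallback sets out from 13 and replaces the cationic C–C bond formation by olefination and oxa-Michael ring closure. Compound 13 reacts through its open form 12 with lithio trimethyl phosphonoacetate (2.2 equiv) to give the hydroperoxy enoate F8. Et2NH in CF3CH2OH closes F8 by 5-exo oxa-Michael addition to the trans methyl ester F9 and the cis methyl ester F10. These are separated, and F10 is re-equilibrated with DBU (retro-oxa-Michael/oxa-Michael) and recycled. LiOH hydrolysis of F9 rejoins the route at 20.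

**Further compounds**
F1 | step 4 | (2R)-2-methyl-1-(2-methyl-1,3-dithian-2-yl)dodec-11-en-2-ol | C=CCCCCCCCC[C@](O)(C)CC1(C)SCCCS1
F2 | step 4 | (4R)-4-hydroxy-4-methyltetradec-13-en-2-one | C=CCCCCCCCC[C@](O)(C)CC(C)=O
F3 | step 4 | (2RS,4R)-4-methyltetradec-13-ene-2,4-diol | C=CCCCCCCCC[C@](O)(C)CC(C)O
F4 | step 4 | (2RS,4R)-4-hydroxy-4-methyltetradec-13-en-2-yl methanesulfonate | C=CCCCCCCCC[C@](O)(C)CC(C)OS(C)(=O)=O
F5 | step 6 | (2RS,4S)-4-[(2-methoxypropan-2-yl)peroxy]-4-methyltetradec-13-en-2-ol | C=CCCCCCCCC[C@@](OOC(C)(C)OC)(C)CC(C)O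
F6 | step 6 | (4S)-4-[(2-methoxypropan-2-yl)peroxy]-4-methyltetradec-13-en-2-one | C=CCCCCCCCC[C@@](OOC(C)(C)OC)(C)CC(C)=O
F7 | step 6 | (3RS,5S)-5-(dec-9-en-1-yl)-3-methoxy-3,5-dimethyl-1,2-dioxolane | C=CCCCCCCCC[C@@]1(C)CC(C)(OC)OO1
F8 | step 8 | methyl (5S)-5-hydroperoxy-3,5-dimethylpentadeca-2,14-dienoate (E/Z mixture) | C=CCCCCCCCC[C@@](OO)(C)CC(C)=CC(=O)OC
F9 | step 8 | methyl 2-[(3R,5S)-5-(dec-9-en-1-yl)-3,5-dimethyl-1,2-dioxolan-3-yl]acetate | C=CCCCCCCCC[C@@]1(C)C[C@](C)(CC(=O)OC)OO1
F10 | step 8 | methyl 2-[(3S,5S)-5-(dec-9-en-1-yl)-3,5-dimethyl-1,2-dioxolan-3-yl]acetate | C=CCCCCCCCC[C@@]1(C)C[C@@](C)(CC(=O)OC)OO1
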